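**Retrosynthetic overview**
- The two angelate esters are put on last; the C7 isopropenyl group comes from α-alkenylation of a C8 ketone, and the C8 ketone/C9 hydroxyl pair comes from a C8=C9 alkene in ring B.
- Ring A is disconnected at C1–C10 and C2–C3, giving a monocyclic acid (C3 carboxyl, C4, quaternary C5 on a cyclohex-2-enyl ring B) and a two-carbon vinyl unit.
- Enabling feature: in ring B the C9=C10 double bond is γ,δ to the C3 carbonyl (C3–C4–C5–C10). A vinyl ketone at C3 therefore reaches C10 through a six-membered chair, and because C5 is quaternary the double bond can only be pushed on to C8=C9, where the ketol is needed.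
- The C4/C5 vicinal methyl pair comes from an Ireland–Claisen rearrangement of (R)-3-methylcyclohex-2-enyl propanoate; the carbinol comes from a CBS reduction.
- Ring order: ring B is bought (3-methylcyclohex-2-enone); ring A is closed in the key step.

Key step: step 4

Remark: eremophilane numbering is used for all decalin intermediates (ring A = C1–C5, C10; ring B = C5–C10; C14 = methyl on C5, C15 = methyl on C4, C11–C13 = isopropenyl on C7); angeloyl = (Z)-2-methylbut-2-enoyl.

**Route**

Step 1
Reactants: 1 3-methylcyclohex-2-en-1-one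
Product: 2 (1R)-3-methylcyclohex-2-en-1-ol
Conditions: (S)-2-methyl-CBS-oxazaborolidine (C18H20BNO, 10 mol %), BH3·SMe2, THF, −20 °C; MeOH
Reagents that add atoms: none
Why: Corey–Bakshi–Shibata reduction, in which the alkenyl arm acts as the large group so that the (S)-catalyst should give the (R)-allylic alcohol, the only stereocentre made with a chiral reagent.

Step 2
Reactants: 2 (1R)-3-methylcyclohex-2-en-1-ol
Product: 3 (1R)-3-methylcyclohex-2-en-1-yl propanoate
Conditions: (EtCO)2O, Et3N, DMAP (cat.), CH2Cl2, 0 °C to rt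
Reagents that add atoms: propanoic anhydride, CCC(=O)OC(=O)CC
Why: DMAP-catalysed O-acylation of a secondary allylic alcohol, which leaves the carbinol centre untouched.

Step 3
Reactants: 3 (1R)-3-methylcyclohex-2-en-1-yl propanoate
Product: 6 (2R)-2-[(1S)-1-methylcyclohex-2-en-1-yl]propanoic acid, via (E)-ketene silyl acetal 4 (not isolated), via trimethylsilyl ester 5 (not isolated)
Conditions: LiN(iPr)2, THF, −78 °C; Me3SiCl, Et3N; −78 to 60 °C; aq. NaOH, then HCl
Reagents that add atoms: none
Why: Ireland–Claisen rearrangement, in which the suprafacial [3,3] shift forms C4–C5 on the ring face the ester oxygen leaves (so the (R)-carbinol becomes the (S)-quaternary C5), and the kinetic (E)-ketene silyl acetal (methyl trans to OSiMe3) reacting through the chair that keeps this methyl away from the ring sets C4 as (R), the arrangement that makes the two methyl groups cis in the decalin (the (Z)-acetal through the boat would converge on the same isomer).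

Step 4
Reactants: 6 (2R)-2-[(1S)-1-methylcyclohex-2-en-1-yl]propanoic acid
Product: 9 (4R,5S,10R)-4,5-dimethyl-cis-bicyclo[4.4.0]dec-8-en-3-one, via acid chloride 7 (not isolated), via vinyl ketone 8 (not isolated)
Conditions: (COCl)2, DMF (cat.), CH2Cl2, 0 °C to rt, evaporate; CH2=CHSnBu3, PdCl2(PPh3)2 (3 mol %), toluene, 50 °C; then MeAlCl2, CH2Cl2, −78 to 0 °C
Reagents that add atoms: tributyl(vinyl)stannane, C=C[Sn](CCCC)(CCCC)CCCC
Why: Oxalyl chloride gives acid chloride 7, and Migita–Stille acylation (an acyl–palladium species, so no free acylium ion that could attack the ring alkene) joins the vinyl group to C3 and makes C2–C3 in vinyl ketone 8; MeAlCl2 then activates the enone, the C9=C10 π bond adds to the terminal carbon C1 (C1–C10), and the resulting C9 carbenium ion/aluminium enolate pair collapses by loss of the axial C8 hydrogen to give the C8=C9 alkene. The closest known reaction types are the palladium-catalysed acylation of vinylstannanes by acid chlorides and the Lewis-acid-induced intramolecular conjugate addition of an alkene to an enone (cation–olefin, "conjugate ene" cyclization). Ring A closes by 6-exo attack on the C9=C10 bond (6-endo with respect to the enone) through a chair, in preference to the seven-membered closure through C9. C10 is the only new stereocentre and is controlled by the tether: C4 hangs on C5 and C1 can reach the adjacent sp2 carbon only on that same face, so H10 ends cis to the C5 methyl (cis ring fusion), while C4 and C5 are not touched. The selectivity needed is in the termination (C8=C9 rather than C9=C10 or a shifted cation): quaternary C5 offers no hydrogen, and after axial entry of C1 the C10 hydrogen lies in the nodal plane of the C9 cation whereas the axial C8 hydrogen is aligned with it; MeAlCl2 serves as proton sink (methane) so that the alkene is not re-protonated.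

Step 5
Reactants: 9 (4R,5S,10R)-4,5-dimethyl-cis-bicyclo[4.4.0]dec-8-en-3-one
Product: 10 (3R,4R,5S,10R)-4,5-dimethyl-cis-bicyclo[4.4.0]dec-8-en-3-ol
Conditions: Li, NH3(l), THF, EtOH, −78 °C; NH4Cl
Reagents that add atoms: none
Why: Dissolving-metal reduction of the ketone should proceed under thermodynamic control to the equatorial C3 alcohol (oxygen trans to the C4 methyl; the epimer would place OH 1,3-diaxial to the C5 methyl), and the isolated C8=C9 alkene is not reduced.

Step 6
Reactants: 10 (3R,4R,5S,10R)-4,5-dimethyl-cis-bicyclo[4.4.0]dec-8-en-3-ol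
Product: 11 (3R,4R,5R,8S,9R,10S)-4,5-dimethyl-cis-bicyclo[4.4.0]decane-3,8,9-triol
Conditions: OsO4 (2 mol %), N-methylmorpholine N-oxide, acetone/H2O, rt
Reagents that add atoms: N-methylmorpholine N-oxide, C[N+]1([O-])CCOCC1; water, O
Why: Catalytic osmium tetroxide syn-dihydroxylation of the only alkene, expected from the face of ring B that carries H10 and the C5 methyl (anti to the axial C5–C4 bond and to C1), which sets the C9 oxygen trans to C1 as in the target.

Step 7
Reactants: 11 (3R,4R,5R,8S,9R,10S)-4,5-dimethyl-cis-bicyclo[4.4.0]decane-3,8,9-triol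
Product: 13 (3R,4R,5R,9R,10S)-3,9-dihydroxy-4,5-dimethyl-cis-bicyclo[4.4.0]decan-8-one, via 8,9-O-dibutylstannylene acetal 12 (not isolated)
Conditions: Bu2SnO, toluene, reflux (−H2O); then Br2 (1 equiv), CH2Cl2, 4 Å MS, rt
Reagents that add atoms: none
Why: Brominolysis of a dibutylstannylene acetal (stannylene-mediated regioselective diol oxidation) oxidises the axial hydroxyl of a cis-1,2-diol, here C8–OH, and leaves the equatorial C9–OH and the isolated, non-stannylated C3–OH, so the ketone should appear at C8.

Step 8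
Reactants: 13 (3R,4R,5R,9R,10S)-3,9-dihydroxy-4,5-dimethyl-cis-bicyclo[4.4.0]decan-8-one
Product: 14 (3R,4R,5R,9R,10S)-3,9-bis(tert-butyldimethylsilyloxy)-4,5-dimethyl-cis-bicyclo[4.4.0]decan-8-one
Conditions: TBSOTf, 2,6-lutidine, CH2Cl2, −78 to 0 °C
Reagents that add atoms: tert-butyldimethylsilyl trifluoromethanesulfonate, CC(C)(C)[Si](C)(C)OS(=O)(=O)C(F)(F)F
Why: Silylation of both secondary hydroxyls protects them against the strong base of the next step and affects no stereocentre.

Step 9
Reactants: 14 (3R,4R,5R,9R,10S)-3,9-bis(tert-butyldimethylsilyloxy)-4,5-dimethyl-cis-bicyclo[4.4.0]decan-8-one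
Product: 16 (3R,4R,5R,7R,9R,10S)-3,9-bis(tert-butyldimethylsilyloxy)eremophil-11-en-8-one, via lithium C7–C8 enolate 15 (not isolated)
Conditions: LiN(SiMe3)2, toluene, −78 to 0 °C; 2-bromopropene, Pd2(dba)3 (2.5 mol %; dba = dibenzylideneacetone), P(t-Bu)3 (10 mol %), rt; AcOH/THF, −78 °C
Reagents that add atoms: 2-bromopropene, CC(Br)=C
Why: Palladium-catalysed α-alkenylation of a ketone enolate (enolate cross-coupling): the base removes a C7 hydrogen (C9 is shielded by its silyloxy group), the enolate couples with the isopropenylpalladium bromide formed by oxidative addition to zerovalent palladium, and low-temperature protonation at C7 of the resulting extended enolate should give the β,γ-unsaturated ketone with the isopropenyl group equatorial, cis to the C9 oxygen, which is the more stable C7 configuration.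

Step 10
Reactants: 16 (3R,4R,5R,7R,9R,10S)-3,9-bis(tert-butyldimethylsilyloxy)eremophil-11-en-8-one
Product: 17 (3R,4R,5R,7R,9R,10S)-3,9-dihydroxyeremophil-11-en-8-one
Conditions: HF·pyridine, pyridine, THF, 0 °C to rt
Reagents that add atoms: none
Why: Buffered acidic fluoride desilylation removes both TBS groups without base, so neither epimerisation at C7/C9 nor migration of the isopropenyl double bond into conjugation is invited.

Step 11
Reactants: 17 (3R,4R,5R,7R,9R,10S)-3,9-dihydroxyeremophil-11-en-8-one
Product: 18 (3R,4R,5R,7R,9R,10S)-3,9-bis[(Z)-2-methylbut-2-enoyloxy]eremophil-11-en-8-one (CNP0174755.1)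
Conditions: angelic acid, 2,4,6-trichlorobenzoyl chloride, Et3N, toluene, rt; then 17, toluene, 70 °C (no DMAP)
Reagents that add atoms: angelic acid, C/C=C(/C)C(=O)O
Why: Yamaguchi-type esterification through the mixed anhydride of angelic and 2,4,6-trichlorobenzoic acid, run without DMAP, should acylate both secondary hydroxyls at the less hindered angeloyl carbonyl and keep the (Z) geometry.

**Compound list**
1 | 3-methylcyclohex-2-en-1-one | CC1=CC(=O)CCC1 | starting material
2 | (1R)-3-methylcyclohex-2-en-1-ol | O[C@H]1C=C(C)CCC1 | intermediate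
3 | (1R)-3-methylcyclohex-2-en-1-yl propanoate | CCC(=O)O[C@H]1C=C(C)CCC1 | intermediate
4 | (1R)-3-methylcyclohex-2-en-1-yl (E)-1-(trimethylsilyloxy)prop-1-enyl ether (ketene silyl acetal, methyl trans to OSiMe3) | C/C=C(/O[Si](C)(C)C)O[C@H]1C=C(C)CCC1 | intermediate
5 | trimethylsilyl (2R)-2-[(1S)-1-methylcyclohex-2-en-1-yl]propanoate | C1C[C@](C)([C@@H](C)C(=O)O[Si](C)(C)C)C=CC1 | intermediate
6 | (2R)-2-[(1S)-1-methylcyclohex-2-en-1-yl]propanoic acid | C1C[C@](C)([C@@H](C)C(=O)O)C=CC1 | intermediate
7 | (2R)-2-[(1S)-1-methylcyclohex-2-en-1-yl]propanoyl chloride | C1C[C@](C)([C@@H](C)C(=O)Cl)C=CC1 | intermediate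
8 | (4R)-4-[(1S)-1-methylcyclohex-2-en-1-yl]pent-1-en-3-one | C1C[C@](C)([C@@H](C)C(=O)C=C)C=CC1 | intermediate
9 | (4R,5S,10R)-4,5-dimethyl-cis-bicyclo[4.4.0]dec-8-en-3-one (cis ring fusion, C4 and C5 methyls cis) | C1C[C@@]2(C)[C@H](CCC(=O)[C@@H]2C)C=C1 | intermediate
10 | (3R,4R,5S,10R)-4,5-dimethyl-cis-bicyclo[4.4.0]dec-8-en-3-ol (3-OH trans to C4 methyl) | C1C[C@@]2(C)[C@H](CC[C@@H](O)[C@@H]2C)C=C1 | intermediate
11 | (3R,4R,5R,8S,9R,10S)-4,5-dimethyl-cis-bicyclo[4.4.0]decane-3,8,9-triol (8,9-diol cis, on the face of H10 and the C5 methyl) | C1C[C@@]2(C)[C@H](CC[C@@H](O)[C@@H]2C)[C@@H](O)[C@H]1O | intermediate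
12 | 8,9-O-dibutylstannylene acetal of triol 11 | C1C[C@@]2(C)[C@H](CC[C@@H](O)[C@@H]2C)[C@@H](O[Sn]3(CCCC)CCCC)[C@H]1O3 | intermediate
13 | (3R,4R,5R,9R,10S)-3,9-dihydroxy-4,5-dimethyl-cis-bicyclo[4.4.0]decan-8-one | C1C[C@@]2(C)[C@H](CC[C@@H](O)[C@@H]2C)[C@@H](O)C1=O | intermediate
14 | (3R,4R,5R,9R,10S)-3,9-bis(tert-butyldimethylsilyloxy)-4,5-dimethyl-cis-bicyclo[4.4.0]decan-8-one | C1C[C@@]2(C)[C@H](CC[C@@H](O[Si](C)(C)C(C)(C)C)[C@@H]2C)[C@@H](O[Si](C)(C)C(C)(C)C)C1=O | intermediate
15 | lithium C7–C8 enolate of 14 | C1C[C@@]2(C)[C@H](CC[C@@H](O[Si](C)(C)C(C)(C)C)[C@@H]2C)[C@@H](O[Si](C)(C)C(C)(C)C)C=1O[Li] | intermediate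
16 | (3R,4R,5R,7R,9R,10S)-3,9-bis(tert-butyldimethylsilyloxy)eremophil-11-en-8-one | C=C(C)[C@H]1C[C@@]2(C)[C@H](CC[C@@H](O[Si](C)(C)C(C)(C)C)[C@@H]2C)[C@@H](O[Si](C)(C)C(C)(C)C)C1=O | intermediate
17 | (3R,4R,5R,7R,9R,10S)-3,9-dihydroxyeremophil-11-en-8-one | C=C(C)[C@H]1C[C@@]2(C)[C@H](CC[C@@H](O)[C@@H]2C)[C@@H](O)C1=O | intermediate
18 | (3R,4R,5R,7R,9R,10S)-3,9-bis[(Z)-2-methylbut-2-enoyloxy]eremophil-11-en-8-one (CNP0174755.1) | C=C(C)[C@H]1C[C@@]2(C)[C@H](CC[C@@H](OC(=O)/C(C)=C\C)[C@@H]2C)[C@@H](OC(=O)/C(C)=C\C)C1=O | target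

**Step count and risks**
Total step count: 11. Longest linear sequence: 11 steps (from 1).

Three steps most likely to fail:

1. Step 4. The C9 carbenium ion may collapse unselectively (hydride or alkyl shift, proton loss toward C10, chloride capture, cyclobutane formation), or the unactivated ring alkene may fail to add to the enone. Fallback, setting out from 6 and rejoining at 10: 6 is converted into the N-methoxy-N-methylamide F1 ((COCl)2, then MeNH(OMe)·HCl, pyridine). Ethynylmagnesium bromide gives the ynone F2, and anti-hydroiodination (NaI, AcOH) gives the (Z)-β-iodo enone F3. An intramolecular Mizoroki–Heck reaction (Pd(OAc)2, PPh3, Ag2CO3, MeCN) closes ring A to the cis-fused dienone F4: syn-carbopalladation places palladium on C9 cis to C1, the C10 hydrogen is anti, and only a C8 hydrogen can undergo β-hydride elimination, so the C8=C9 alkene is formed by rule. Li/NH3/EtOH then reduces the ring A enone of F4 through the saturated ketone to the equatorial alcohol 10. In this fallback the two ring A bonds are made in separate flasks.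

2. Step 9. Possible failures are double alkenylation, migration of the new double bond into conjugation with the ketone, or protonation of C7 from the wrong face. Fallback, setting out from 14 and rejoining at 16: Saegusa–Ito oxidation (LiN(SiMe3)2, Me3SiCl; then Pd(OAc)2, MeCN) gives the enone F5, and α-iodination (I2, pyridine) gives the iodo enone F6. Suzuki–Miyaura coupling with isopropenylboronic acid pinacol ester (PdCl2(dppf), dppf = 1,1'-bis(diphenylphosphino)ferrocene, K3PO4) gives the 7-isopropenyl enone F7. Conjugate reduction with [(Ph3P)CuH]6 and protonation at C7 then lead to 16.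

3. Step 11. Possible failures are Z-to-E isomerisation of the angeloyl unit (tiglate formation), base- or heat-induced migration of the isopropenyl double bond, or incomplete acylation of the hindered C3 hydroxyl. Fallback, setting out from 17 and rejoining at 18: both hydroxyls are acylated with 2-[bis(2,2,2-trifluoroethoxy)phosphoryl]propanoic acid (DCC, DMAP) to the bis-phosphonate F8, and a Still–Gennari olefination with acetaldehyde (KN(SiMe3)2, 18-crown-6, THF, −78 °C) builds both (Z)-2-methylbut-2-enoates in place.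

Further compounds
F1 | step 4 | (2R)-N-methoxy-N-methyl-2-[(1S)-1-methylcyclohex-2-en-1-yl]propanamide | C1C[C@](C)([C@@H](C)C(=O)N(C)OC)C=CC1
F2 | step 4 | (4R)-4-[(1S)-1-methylcyclohex-2-en-1-yl]pent-1-yn-3-one | C1C[C@](C)([C@@H](C)C(=O)C#C)C=CC1
F3 | step 4 | (1Z,4R)-1-iodo-4-[(1S)-1-methylcyclohex-2-en-1-yl]pent-1-en-3-one | C1C[C@](C)([C@@H](C)C(=O)/C=C\I)C=CC1
F4 | step 4 | cis-fused 4,5-dimethylbicyclo[4.4.0]deca-1,8-dien-3-one (C1=C2 enone in ring A, C8=C9 in ring B, C4 and C5 methyls cis, ring fusion as in 9) | C1C[C@@]2(C)[C@H](C=CC(=O)[C@@H]2C)C=C1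
F5 | step 9 | 3,9-bis(tert-butyldimethylsilyloxy)-4,5-dimethyl-cis-bicyclo[4.4.0]dec-6-en-8-one (stereocentres as in 14) | C1=C[C@@]2(C)[C@H](CC[C@@H](O[Si](C)(C)C(C)(C)C)[C@@H]2C)[C@@H](O[Si](C)(C)C(C)(C)C)C1=O
F6 | step 9 | 7-iodo derivative of F5 | IC1=C[C@@]2(C)[C@H](CC[C@@H](O[Si](C)(C)C(C)(C)C)[C@@H]2C)[C@@H](O[Si](C)(C)C(C)(C)C)C1=O
F7 | step 9 | 3,9-bis(tert-butyldimethylsilyloxy)eremophila-6,11-dien-8-one (stereocentres as in 14) | C=C(C)C1=C[C@@]2(C)[C@H](CC[C@@H](O[Si](C)(C)C(C)(C)C)[C@@H]2C)[C@@H](O[Si](C)(C)C(C)(C)C)C1=O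
F8 | step 11 | 3,9-bis{2-[bis(2,2,2-trifluoroethoxy)phosphoryl]propanoyloxy} derivative of 17 (phosphonate α-carbons as mixtures) | C=C(C)[C@H]1C[C@@]2(C)[C@H](CC[C@@H](OC(=O)C(C)P(=O)(OCC(F)(F)F)OCC(F)(F)F)[C@@H]2C)[C@@H](OC(=O)C(C)P(=O)(OCC(F)(F)F)OCC(F)(F)F)C1=O
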